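## Structural features

The target 18 is an achiral, pentabrominated tris-catechol: three benzene rings joined in a row by two methylene bridges. On the central ring B, C1 carries the CH2 arm to ring A, C2 the CH2 arm to ring C, C3 a bromine, C4 and C5 the hydroxyls and C6 a hydrogen; rings A and C are identical 2,3-dibromo-4,5-dihydroxyphenyl groups bound through their C1. There is no stereocentre, so any stereocentre that appears on the way only has to be erasable. The fragile elements are the three catechols (oxidized to o-quinones by air in base and by many oxidants), the five aryl–bromine bonds (lost to low-valent metals, organolithiums and strongly reducing cathodes) and the two diarylmethane bridges para to a phenolic oxygen (ipso attack and benzyl loss under strongly electrophilic conditions). The real difficulty is regiochemical: two adjacent bromines on each outer ring but exactly one on ring B, next to an ortho-dibenzyl pattern that cannot be assembled by aryl-metal chemistry on polybromoarenes. The route exploits that, with the C3 bromine set aside, the carbon skeleton has a twofold axis through the midpoints of the C1–C2 and C4–C5 bonds of ring B. Each half is the same aryl–CH2–CH–CH2–C(O) chain (ring A arm, C1, C6, C5 and ring C arm, C2, C3, C4), so C1–C2 can be made by joining two identical radicals centred on the future C1 and C2.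

## Logic of the disconnections

18 ⇒ 17. The four aryl O–S bonds of rings A and C are cut last. Free catechols on the outer rings would not survive an anode, a hydride, iodine/DMSO or Br2, whereas as methanesulfonates they are electron-poor and inert, and the free catechol of ring B stands out from them. Nothing is gained in skeleton, but all earlier chemistry becomes possible. The forward step must hydrolyse four sulfonates without touching C–Br bonds and with oxygen excluded.

17 ⇒ 16. The C3–Br bond of ring B is cut because it is the only element that breaks the twofold symmetry. The gain is a symmetric precursor in which C3 and C6 are equivalent. The forward step must brominate the only activated ring once and stop.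

16 ⇒ 14 (through 15). No skeletal bond is cut; ring B is taken back from the arene to the acyloin oxidation level by returning hydrogens to C1, C2, C3 and C6. The reason is that the acyloin is the direct product of closing C4–C5 and already carries both oxygens in place. The gain is a saturated ring that can be made from an open chain. The forward step must dehydrogenate twice and stop at the catechol.

14 ⇒ 13. The C4–C5 bond is cut between the carbonyl and the carbinol carbon. This opens ring B to a symmetric 1,6-dialdehyde whose two termini are identical. The forward step needs one aldehyde made nucleophilic (carbene umpolung) faster than base-mediated intramolecular aldol.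

13 ⇒ 12. No bond is cut; the aldehydes are traced back to methyl esters, which are inert spectators during the radical coupling and need no exchange in methanol. The forward step is a partial reduction that must stop at the aldehyde twice.

12 ⇒ 11 + 11. The C1–C2 bond of the future ring B is cut. This halves the molecule into two copies of one half-ester. The forward step must generate a secondary alkyl radical by decarboxylation and dimerize it before it is oxidized further, with the arenes and C–Br bonds inert at both electrodes.

11 ⇒ 9 (through 10) ⇒ 7 + 8. The C–CO2H bond of a geminal diacid and the bond between the branched carbon and the CH2 of the acetate arm are cut. This places the free acid on the branched carbon and the ester on the CH2 arm without ambiguity. Opening a substituted succinic anhydride with methanol would give both half-esters, and the wrong one would give a primary radical and crossed dimers at the anode. The forward steps need C- rather than O-alkylation of 7 and a hydrolysis–decarboxylation that spares the methyl ester.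

7 ⇒ 4 + 5 (through 6). The benzylic CH2–C bond is cut. The aldehyde is used directly, so no benzylic halide and no strong base are needed. The forward step must reduce the alkylidene intermediate without touching C–Br or O–S bonds.

4 ⇒ 3 ⇒ 2 ⇒ 1. The two O–S bonds, the O–CH3 bond and the C–Br bond next to the aldehyde are cut in turn, back to 1. The directing effects in 1 (position para to OMe) place the second bromine adjacent to the first. The forward steps are standard arene and phenol chemistry.

## Other disconnections considered

Alternative 1: Late pentabromination. The cut removes all five C–Br bonds at once (C2–Br and C3–Br of rings A and C, C3–Br of ring B) and leads to the bromine-free tris(guaiacol) A1. In the forward key step A1 would be treated with catalytic NH4VO3, H2O2 and KBr in weakly acidic medium; peroxovanadate oxidizes bromide to an electrophilic bromine species that substitutes the arenes five times to give A2, and cleavage of three methyl ethers would give 18.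
- In its favour: it mimics the marine bromoperoxidases, uses a cheap and benign oxidant, and the innate directing effects point the right way (each OH directs to C3 of its ring, each OMe para to C2 of rings A and C).
- Against it here: five substitutions on three rings of nearly equal nucleophilicity must stop at exactly the right sites. C6 of ring B (ortho to its OMe) has to stay free while the hindered C2 of rings A and C, between the CH2 arm and the C3 bromine, is brominated. Both bridges stand para to a free phenol, so ipso attack with loss of a benzyl cation or quinone methide threatens the skeleton. A1 itself needs a regioselective benzylation next to an existing arm.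
- Comparison: on structure, both plans reach the same skeleton, and the alternative avoids the protecting-group exchange. On mechanism, both place the ring B bromine by phenol-directed substitution, but the chosen plan fixes four bromines on a simple vanillin-derived ring and adds the fifth when ring B is the only activated ring. On step economy and reagent hazard the alternative is clearly the better; the chosen plan is better in certainty of bromine placement.

Alternative 2: Ynedione Diels–Alder. The cut is a retro-[4+2] across C6–C1 and C2–C3 of ring B, with C1=C2 as the former alkyne and both benzylic carbons at the ketone level. In the forward key step the bis(aroyl)acetylene A3 and the diene A4 would combine thermally to the cyclohexa-1,4-diene A5. Dehydrogenation, reduction of both diaryl ketones to CH2, bromination of ring B and cleavage of six methyl ethers would follow.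
- In its favour: two bonds and the ring form in one concerted step with well-matched electronics, symmetry removes any regio- or stereochemical question, the ring B oxygens arrive in place, and A5 is one dehydrogenation from the arene.
- Against it here: the resulting 1,2-diaroylbenzene is hard to deoxygenate. Partial reduction gives a hydroxy ketone that closes to a lactol and on to an isobenzofuran or phthalan, hydrazine-based methods would give a phthalazine, and dissolving metals or hydrogenolysis endanger four aryl bromides.
- Comparison: on mechanism of the key step the alternative is the better (a thermal cycloaddition is more predictable than an anodic radical dimerization), and it is also better in building ring B directly. Overall step economy is about equal. The chosen plan is better on structure, because the benzylic carbons are at the CH2 level from the start; the final deprotections are equal as one-step operations.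

Alternative 3: Umpoled ring B. The cut is the bond between the ring A CH2 and C1 of ring B, with ring B as an electrophilic dienone. In the forward key step the benzylzinc bromide A6, activated by MgCl2, would add 1,2 to the carbonyl of the quinone monoketal A7 to give the tertiary dienol A8 (racemic; its one stereocentre disappears on aromatization). Reductive aromatization with loss of the hydroxyl and one methoxy group, bromination of ring B and cleavage of six methyl ethers would follow.
- In its favour: zinc inserts into a benzylic C–Br bond in the presence of aryl bromides, no electrochemistry is needed, and ring B enters close to the arene oxidation level. The two arms are introduced separately, so rings A and C could differ; on this modularity the alternative is the better.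
- Against it here: the carbonyl of A7 is a vinylogous ester flanked by a benzyl-substituted alkene carbon, so 1,2-addition is expected to be slow and to compete with conjugate addition–elimination and benzyl homocoupling. A8 is an acid-sensitive quinol ketal that can undergo a 1,2-benzyl shift on ionization, which would scramble the ortho-dibenzyl pattern. The rearomatization needs a reductant that spares four aryl bromides, and A7 requires its own synthesis of a ring B phenol already bearing the ring C arm.
- Comparison: both plans are equal in needing no stereocontrol. On mechanism, the alternative is a polar addition to a hindered carbonyl and the chosen plan a radical coupling of unhindered identical partners. On step economy the alternative is expected to be somewhat longer (two fragments, ketal formation, aromatization); the chosen plan uses one building block twice.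

Key step: step 7

Assumption: 5-bromovanillin (1), the commercial monobromination product of vanillin, is taken as the starting point. Compounds 12 to 15 are carried as diastereomer mixtures and drawn without stereodescriptors, because their stereocentres are formed without control and are all erased in step 10.

## Route

Step 1
Reactants: 1 5-bromovanillin (3-bromo-4-hydroxy-5-methoxybenzaldehyde)
Product: 2 2,3-dibromo-4-hydroxy-5-methoxybenzaldehyde
Conditions: Br2 (1.2 equiv), Fe powder (5 mol %), AcOH, 20 to 60 °C
Reagents that add atoms: bromine, BrBr
Why: Electrophilic aromatic bromination with FeBr3 formed in situ; of the two free positions, the one para to the methoxy group should react in preference to the position squeezed between CHO and OMe, which sets the vicinal dibromide of rings A and C.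

Step 2
Reactants: 2 2,3-dibromo-4-hydroxy-5-methoxybenzaldehyde
Product: 3 2,3-dibromo-4,5-dihydroxybenzaldehyde
Conditions: BBr3 (2.5 equiv), CH2Cl2, −78 to 20 °C; then H2O
Reagents that add atoms: none
Why: Lewis-acid ether cleavage (BBr3 demethylation): bromide attacks the O-methyl carbon of the boron-complexed aryl ether in an SN2 step, and the aldehyde and aryl bromides should be untouched at this temperature.

Step 3
Reactants: 3 2,3-dibromo-4,5-dihydroxybenzaldehyde
Product: 4 2,3-dibromo-4,5-bis(methylsulfonyloxy)benzaldehyde
Conditions: MsCl (2.5 equiv), Et3N (3 equiv), CH2Cl2, 0 °C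
Reagents that add atoms: methanesulfonyl chloride, CS(=O)(=O)Cl
Why: O-Sulfonylation of both phenols (via sulfene); the bis-methanesulfonate is electron-poor, stable to acid, hydride at low temperature, halogens and the anode, and is removed at the end by hydrolysis alone.

Step 4
Reactants: 4 2,3-dibromo-4,5-bis(methylsulfonyloxy)benzaldehyde; 5 Meldrum's acid (2,2-dimethyl-1,3-dioxane-4,6-dione)
Product: 7 5-[2,3-dibromo-4,5-bis(methylsulfonyloxy)benzyl]-2,2-dimethyl-1,3-dioxane-4,6-dione, via arylidene Meldrum's acid 6 (not isolated)
Conditions: Hantzsch ester (diethyl 2,6-dimethyl-1,4-dihydropyridine-3,5-dicarboxylate, 1.1 equiv), L-proline (20 mol %), EtOH, 25 °C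
Reagents that add atoms: none
Why: Knoevenagel condensation followed by conjugate transfer hydrogenation of the very electrophilic alkylidene Meldrum's acid by the dihydropyridine (organocatalytic reductive alkylation); the benzylic C–C bond is made from the aldehyde without a benzylic halide or a metal hydride.

Step 5
Reactants: 7 5-[2,3-dibromo-4,5-bis(methylsulfonyloxy)benzyl]-2,2-dimethyl-1,3-dioxane-4,6-dione; 8 methyl bromoacetate
Product: 9 methyl 2-{5-[2,3-dibromo-4,5-bis(methylsulfonyloxy)benzyl]-2,2-dimethyl-4,6-dioxo-1,3-dioxan-5-yl}acetate
Conditions: K2CO3 (1.5 equiv), DMF, 20 °C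
Reagents that add atoms: none
Why: SN2 C-alkylation of the stabilized anion of a 5-monosubstituted Meldrum's acid with a reactive α-halo ester; carbonate at room temperature should leave the aryl sulfonates intact.

Step 6
Reactants: 9 methyl 2-{5-[2,3-dibromo-4,5-bis(methylsulfonyloxy)benzyl]-2,2-dimethyl-4,6-dioxo-1,3-dioxan-5-yl}acetate
Product: 11 racemic 2-[2,3-dibromo-4,5-bis(methylsulfonyloxy)benzyl]-4-methoxy-4-oxobutanoic acid, via geminal diacid 10 (not isolated)
Conditions: DMF/H2O (10:1), 100 °C
Reagents that add atoms: water, O
Why: Hydrolytic opening of the dialkylated Meldrum's acid with loss of acetone, then thermal malonic acid decarboxylation; the two ring carbonyls are equivalent and the methyl ester is not attacked in neutral medium, so the acid ends up only on the branched carbon, whose single stereocentre is formed racemic.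

Step 7
Reactants: 11 racemic 2-[2,3-dibromo-4,5-bis(methylsulfonyloxy)benzyl]-4-methoxy-4-oxobutanoic acid (two molecules)
Product: 12 dimethyl 3,4-bis[2,3-dibromo-4,5-bis(methylsulfonyloxy)benzyl]hexanedioate (meso and racemic diastereomers)
Conditions: Pt anode, Pt cathode, undivided cell, NaOMe (0.1 equiv), MeOH/MeCN, about 0.25 A cm−2, 25–35 °C
Reagents that add atoms: none
Why: Kolbe electrolysis: the carboxylate of 11 is discharged at the platinum anode to an acyloxy radical that loses CO2 at once, and two of the resulting secondary alkyl radicals, held at high stationary concentration in the carboxylate layer on the electrode, combine to form the C1–C2 bond of the future ring B. The closest known reaction type is the anodic decarboxylative homodimerization of succinic and glutaric half-esters to adipates and suberates. No ring is closed in this step. Two stereocentres (C3 and C4 of the adipate) arise without any controlling element, so 12 should be a meso/racemic mixture, which is acceptable because both centres become sp2 carbons of ring B in step 10. The step needs radical coupling to win over further oxidation of the secondary radical to a carbocation, over radical disproportionation, over oxidation of the arenes and over cathodic cleavage of C–Br bonds. High current density on smooth platinum, a concentrated and only about one-tenth neutralized solution, and the β-ester group, which makes the radical harder to oxidize, favour coupling. The rings, each with two bromines and two sulfonyloxy groups, lie well above the carboxylate in oxidation potential, and the platinum cathode discharges protons far below the potential needed to reduce an aryl bromide. The regiodefined half-ester from step 6 ensures that only the secondary radical centred on the future C1/C2 is formed.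

Step 8
Reactants: 12 dimethyl 3,4-bis[2,3-dibromo-4,5-bis(methylsulfonyloxy)benzyl]hexanedioate
Product: 13 3,4-bis[2,3-dibromo-4,5-bis(methylsulfonyloxy)benzyl]hexanedial (meso and racemic diastereomers)
Conditions: i-Bu2AlH (DIBAL-H, 2.2 equiv), CH2Cl2, −78 °C; then MeOH, aq. KNaC4H4O6
Reagents that add atoms: none
Why: Partial reduction of the esters to aldehydes through the tetrahedral aluminium hemiacetals, which are stable at −78 °C and collapse only on work-up; aryl bromides and aryl sulfonates should not react with the hydride at this temperature.

Step 9
Reactants: 13 3,4-bis[2,3-dibromo-4,5-bis(methylsulfonyloxy)benzyl]hexanedial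
Product: 14 2-hydroxy-4,5-bis[2,3-dibromo-4,5-bis(methylsulfonyloxy)benzyl]cyclohexan-1-one (mixture of diastereomers)
Conditions: 3-benzyl-5-(2-hydroxyethyl)-4-methylthiazolium chloride (20 mol %), Et3N (0.5 equiv), 1,4-dioxane/EtOH, 70 °C, Ar
Reagents that add atoms: none
Why: Intramolecular benzoin (acyloin) condensation under N-heterocyclic carbene catalysis: the Breslow intermediate of one aldehyde adds to the other in a 6-exo-trig closure that forms C4–C5, as known for aliphatic 1,6-dialdehydes; the new carbinol centre is formed without control and is erased in step 10.

Step 10
Reactants: 14 2-hydroxy-4,5-bis[2,3-dibromo-4,5-bis(methylsulfonyloxy)benzyl]cyclohexan-1-one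
Product: 16 4,5-bis[2,3-dibromo-4,5-bis(methylsulfonyloxy)benzyl]benzene-1,2-diol, via ring B diketone 15 (not isolated)
Conditions: I2 (20 mol %), DMSO, 90 °C
Reagents that add atoms: none
Why: Iodine-catalysed dehydrogenative aromatization with DMSO as terminal oxidant, the pathway by which cyclohexanones are converted into catechols: the enediol of the acyloin is oxidized to the 1,2-dione, whose enol is iodinated at C3 and loses HI, and tautomerization gives the catechol while DMSO reoxidizes HI to I2. Iodine is too weak an oxidant to take the catechol on to the o-quinone, and all three stereocentres of 14 disappear.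

Step 11
Reactants: 16 4,5-bis[2,3-dibromo-4,5-bis(methylsulfonyloxy)benzyl]benzene-1,2-diol
Product: 17 3-bromo-4,5-bis[2,3-dibromo-4,5-bis(methylsulfonyloxy)benzyl]benzene-1,2-diol
Conditions: Br2 (1.0 equiv), CH2Cl2/AcOH, −20 to 0 °C
Reagents that add atoms: bromine, BrBr
Why: Electrophilic aromatic bromination ortho to a phenolic OH; ring B is the only ring with free hydroxyls, C3 and C6 are equivalent by symmetry, and rings A and C (two Br, two sulfonyloxy groups each) are inert, while the first bromine deactivates ring B enough that one equivalent at low temperature should stop at the monobromide.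

Step 12
Reactants: 17 3-bromo-4,5-bis[2,3-dibromo-4,5-bis(methylsulfonyloxy)benzyl]benzene-1,2-diol
Product: 18 3-bromo-4,5-bis(2,3-dibromo-4,5-dihydroxybenzyl)benzene-1,2-diol (target)
Conditions: KOH (aq., 12 equiv), MeOH/1,4-dioxane, 60 °C, Ar, degassed; then aq. HCl
Reagents that add atoms: none
Why: Base hydrolysis of aryl methanesulfonates by attack of hydroxide at sulfur (or E1cB through sulfene), which frees the four phenoxides; aryl C–Br bonds are inert to hydroxide under these conditions, and exclusion of oxygen should prevent oxidation of the catecholates before acidification.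

## Compound list

1 | 5-bromovanillin (3-bromo-4-hydroxy-5-methoxybenzaldehyde) | COc1cc(C=O)cc(Br)c1O | starting material
2 | 2,3-dibromo-4-hydroxy-5-methoxybenzaldehyde | COc1cc(C=O)c(Br)c(Br)c1O | intermediate
3 | 2,3-dibromo-4,5-dihydroxybenzaldehyde | O=Cc1cc(O)c(O)c(Br)c1Br | intermediate
4 | 2,3-dibromo-4,5-bis(methylsulfonyloxy)benzaldehyde | O=Cc1cc(OS(C)(=O)=O)c(OS(C)(=O)=O)c(Br)c1Br | intermediate
5 | Meldrum's acid (2,2-dimethyl-1,3-dioxane-4,6-dione) | CC1(C)OC(=O)CC(=O)O1 | starting material
6 | 5-[2,3-dibromo-4,5-bis(methylsulfonyloxy)benzylidene]-2,2-dimethyl-1,3-dioxane-4,6-dione (formed in the flask in step 4) | CC1(C)OC(=O)C(=Cc2cc(OS(C)(=O)=O)c(OS(C)(=O)=O)c(Br)c2Br)C(=O)O1 | intermediate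
7 | 5-[2,3-dibromo-4,5-bis(methylsulfonyloxy)benzyl]-2,2-dimethyl-1,3-dioxane-4,6-dione | CC1(C)OC(=O)C(Cc2cc(OS(C)(=O)=O)c(OS(C)(=O)=O)c(Br)c2Br)C(=O)O1 | intermediate
8 | methyl bromoacetate | COC(=O)CBr | starting material
9 | methyl 2-{5-[2,3-dibromo-4,5-bis(methylsulfonyloxy)benzyl]-2,2-dimethyl-4,6-dioxo-1,3-dioxan-5-yl}acetate | COC(=O)CC1(Cc2cc(OS(C)(=O)=O)c(OS(C)(=O)=O)c(Br)c2Br)C(=O)OC(C)(C)OC1=O | intermediate
10 | 2-[2,3-dibromo-4,5-bis(methylsulfonyloxy)benzyl]-2-(2-methoxy-2-oxoethyl)propanedioic acid (formed in the flask in step 6) | COC(=O)CC(Cc1cc(OS(C)(=O)=O)c(OS(C)(=O)=O)c(Br)c1Br)(C(=O)O)C(=O)O | intermediate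
11 | racemic 2-[2,3-dibromo-4,5-bis(methylsulfonyloxy)benzyl]-4-methoxy-4-oxobutanoic acid | COC(=O)CC(Cc1cc(OS(C)(=O)=O)c(OS(C)(=O)=O)c(Br)c1Br)C(=O)O | intermediate
12 | dimethyl 3,4-bis[2,3-dibromo-4,5-bis(methylsulfonyloxy)benzyl]hexanedioate (meso and racemic diastereomers) | COC(=O)CC(Cc1cc(OS(C)(=O)=O)c(OS(C)(=O)=O)c(Br)c1Br)C(CC(=O)OC)Cc1cc(OS(C)(=O)=O)c(OS(C)(=O)=O)c(Br)c1Br | intermediate
13 | 3,4-bis[2,3-dibromo-4,5-bis(methylsulfonyloxy)benzyl]hexanedial (meso and racemic diastereomers) | O=CCC(Cc1cc(OS(C)(=O)=O)c(OS(C)(=O)=O)c(Br)c1Br)C(CC=O)Cc1cc(OS(C)(=O)=O)c(OS(C)(=O)=O)c(Br)c1Br | intermediate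
14 | 2-hydroxy-4,5-bis[2,3-dibromo-4,5-bis(methylsulfonyloxy)benzyl]cyclohexan-1-one (mixture of diastereomers) | O=C1CC(Cc2cc(OS(C)(=O)=O)c(OS(C)(=O)=O)c(Br)c2Br)C(Cc2cc(OS(C)(=O)=O)c(OS(C)(=O)=O)c(Br)c2Br)CC1O | intermediate
15 | 4,5-bis[2,3-dibromo-4,5-bis(methylsulfonyloxy)benzyl]cyclohexane-1,2-dione (cis and trans, largely enolized; formed in the flask in step 10) | O=C1CC(Cc2cc(OS(C)(=O)=O)c(OS(C)(=O)=O)c(Br)c2Br)C(Cc2cc(OS(C)(=O)=O)c(OS(C)(=O)=O)c(Br)c2Br)CC1=O | intermediate
16 | 4,5-bis[2,3-dibromo-4,5-bis(methylsulfonyloxy)benzyl]benzene-1,2-diol | Oc1cc(Cc2cc(OS(C)(=O)=O)c(OS(C)(=O)=O)c(Br)c2Br)c(Cc2cc(OS(C)(=O)=O)c(OS(C)(=O)=O)c(Br)c2Br)cc1O | intermediate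
17 | 3-bromo-4,5-bis[2,3-dibromo-4,5-bis(methylsulfonyloxy)benzyl]benzene-1,2-diol | Oc1cc(Cc2cc(OS(C)(=O)=O)c(OS(C)(=O)=O)c(Br)c2Br)c(Cc2cc(OS(C)(=O)=O)c(OS(C)(=O)=O)c(Br)c2Br)c(Br)c1O | intermediate
18 | 3-bromo-4,5-bis(2,3-dibromo-4,5-dihydroxybenzyl)benzene-1,2-diol (achiral) | Oc1cc(Cc2cc(O)c(O)c(Br)c2Cc2cc(O)c(O)c(Br)c2Br)c(Br)c(Br)c1O | target

## Step count and risk

Total step count: 12. Longest linear sequence: 12 steps (1 to 18); step 7 uses two molecules of the same intermediate, so there is no separate branch.

Step 7 (key step). The most likely failure is over-oxidation of the secondary radical to the carbocation, followed by capture by methanol or loss of a proton to a butenoate, together with radical disproportionation; both are typical of α-branched acids and are made worse if poor solubility forces dilute conditions. The fallback sets out from 11 and returns at 12. Compound 11 would be condensed with H2O2 and DCC to the symmetrical bis{2-[2,3-dibromo-4,5-bis(methylsulfonyloxy)benzyl]-4-methoxy-4-oxobutanoyl} peroxide F1. Photolysis of F1 as a solid film at about −60 °C should expel two CO2 and let the radical pair combine within the lattice to 12, with no electrode present to oxidize the radicals further.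

Step 8. Partial reduction may fail to stop uniformly at both termini, leaving over-reduced hydroxy aldehyde or unreduced ester, and the enolizable dialdehyde may suffer on purification. The fallback sets out from 12 and returns at 13. Exhaustive reduction with LiBH4 in THF would give 3,4-bis[2,3-dibromo-4,5-bis(methylsulfonyloxy)benzyl]hexane-1,6-diol F2, and a double Swern oxidation of F2 would give 13, used crude.

Step 9. Base-mediated intramolecular aldol condensation of the 1,6-dialdehyde to a cyclopentenecarbaldehyde may outrun formation of the Breslow intermediate. The fallback sets out from 13 and returns at 15. Reductive pinacol cyclization with SmI2 (THF, t-BuOH, −78 °C, no HMPA so that aryl bromides are spared) would give 4,5-bis[2,3-dibromo-4,5-bis(methylsulfonyloxy)benzyl]cyclohexane-1,2-diol F3. Swern oxidation of both carbinols would give 15, which then goes through the conditions of step 10 to 16.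

Step 10. Ring iodination of the newly formed electron-rich catechol, or a stall at the dione stage, may occur. The fallback sets out from 14 and returns at 16. Compound 14 would be oxidized with Dess–Martin periodinane to 15, which is isolated and converted with TMSOTf/Et3N into 2,3-bis(trimethylsilyloxy)-5,6-bis[2,3-dibromo-4,5-bis(methylsulfonyloxy)benzyl]cyclohexa-1,3-diene F4. Dehydrogenation of this cyclohexadiene with DDQ would give the catechol bis(trimethylsilyl) ether F5, protected against quinone formation, and aqueous acid work-up would give 16.

Step 11. A second bromination at C6, or oxidation of the free catechol to the o-quinone by Br2, may occur. The fallback sets out from 14 and returns at 17; it introduces the bromine before aromatization. Compound 15 (from 14 with Dess–Martin periodinane) would be treated with 1.0 equiv Br2 in CH2Cl2 at 0 °C to give 3-bromo-2-hydroxy-4,5-bis[2,3-dibromo-4,5-bis(methylsulfonyloxy)benzyl]cyclohex-2-en-1-one F6. In F6 the halogen sits on the enol carbon and a second bromination is disfavoured; aromatization of F6 under the I2/DMSO conditions of step 10 would give 17.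

## Further compounds

F1 | step 7 | bis{2-[2,3-dibromo-4,5-bis(methylsulfonyloxy)benzyl]-4-methoxy-4-oxobutanoyl} peroxide (mixture of diastereomers) | COC(=O)CC(Cc1cc(OS(C)(=O)=O)c(OS(C)(=O)=O)c(Br)c1Br)C(=O)OOC(=O)C(CC(=O)OC)Cc1cc(OS(C)(=O)=O)c(OS(C)(=O)=O)c(Br)c1Br
F2 | step 8 | 3,4-bis[2,3-dibromo-4,5-bis(methylsulfonyloxy)benzyl]hexane-1,6-diol (meso and racemic) | OCCC(Cc1cc(OS(C)(=O)=O)c(OS(C)(=O)=O)c(Br)c1Br)C(CCO)Cc1cc(OS(C)(=O)=O)c(OS(C)(=O)=O)c(Br)c1Br
F3 | step 9 | 4,5-bis[2,3-dibromo-4,5-bis(methylsulfonyloxy)benzyl]cyclohexane-1,2-diol (mixture of diastereomers) | OC1CC(Cc2cc(OS(C)(=O)=O)c(OS(C)(=O)=O)c(Br)c2Br)C(Cc2cc(OS(C)(=O)=O)c(OS(C)(=O)=O)c(Br)c2Br)CC1O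
F4 | step 10 | 2,3-bis(trimethylsilyloxy)-5,6-bis[2,3-dibromo-4,5-bis(methylsulfonyloxy)benzyl]cyclohexa-1,3-diene (cis and trans) | C[Si](C)(C)OC1=CC(Cc2cc(OS(C)(=O)=O)c(OS(C)(=O)=O)c(Br)c2Br)C(Cc2cc(OS(C)(=O)=O)c(OS(C)(=O)=O)c(Br)c2Br)C=C1O[Si](C)(C)C
F5 | step 10 | 1,2-bis(trimethylsilyloxy)-4,5-bis[2,3-dibromo-4,5-bis(methylsulfonyloxy)benzyl]benzene | C[Si](C)(C)Oc1cc(Cc2cc(OS(C)(=O)=O)c(OS(C)(=O)=O)c(Br)c2Br)c(Cc2cc(OS(C)(=O)=O)c(OS(C)(=O)=O)c(Br)c2Br)cc1O[Si](C)(C)C
F6 | step 11 | 3-bromo-2-hydroxy-4,5-bis[2,3-dibromo-4,5-bis(methylsulfonyloxy)benzyl]cyclohex-2-en-1-one (cis and trans) | O=C1CC(Cc2cc(OS(C)(=O)=O)c(OS(C)(=O)=O)c(Br)c2Br)C(Cc2cc(OS(C)(=O)=O)c(OS(C)(=O)=O)c(Br)c2Br)C(Br)=C1O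
A1 | alternative 1 | 4,5-bis(4-hydroxy-3-methoxybenzyl)-2-methoxyphenol | COc1cc(Cc2cc(OC)c(O)cc2Cc2cc(OC)c(O)cc2)ccc1O
A2 | alternative 1 | 2-bromo-3,4-bis(2,3-dibromo-4-hydroxy-5-methoxybenzyl)-6-methoxyphenol | COc1cc(Cc2cc(OC)c(O)c(Br)c2Cc2cc(OC)c(O)c(Br)c2Br)c(Br)c(Br)c1O
A3 | alternative 2 | 1,4-bis(2,3-dibromo-4,5-dimethoxyphenyl)but-2-yne-1,4-dione | O=C(C#CC(=O)c1cc(OC)c(OC)c(Br)c1Br)c1cc(OC)c(OC)c(Br)c1Br
A4 | alternative 2 | 2,3-dimethoxybuta-1,3-diene | C=C(OC)C(OC)=C
A5 | alternative 2 | 1,2-bis(2,3-dibromo-4,5-dimethoxybenzoyl)-4,5-dimethoxycyclohexa-1,4-diene | COC1=C(OC)CC(C(=O)c2cc(OC)c(OC)c(Br)c2Br)=C(C(=O)c2cc(OC)c(OC)c(Br)c2Br)C1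
A6 | alternative 3 | (2,3-dibromo-4,5-dimethoxybenzyl)zinc bromide | COc1cc(C[Zn]Br)c(Br)c(Br)c1OC
A7 | alternative 3 | 2-(2,3-dibromo-4,5-dimethoxybenzyl)-4,4,5-trimethoxycyclohexa-2,5-dien-1-one | COC1=CC(=O)C(Cc2cc(OC)c(OC)c(Br)c2Br)=CC1(OC)OC
A8 | alternative 3 | racemic 1,2-bis(2,3-dibromo-4,5-dimethoxybenzyl)-4,4,5-trimethoxycyclohexa-2,5-dien-1-ol | OC1(Cc2cc(OC)c(OC)c(Br)c2Br)C=C(OC)C(OC)(OC)C=C1Cc1cc(OC)c(OC)c(Br)c1Br
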